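**Plan**

- Cuts, in retrosynthetic order: the O–CH3 bond at C3, the C3–O bond of ring C (back to the C3–H of a (2S)-flavanone), the C2–C1' bond joining ring C to ring B, and the C2 carbon of the pyranone (back to a ring A acetophenone).
- Forward order: ring C is closed first, as a chromone, on the ring A acetophenone, whose single free phenol becomes O1. The 5-O-methyl is exchanged for benzyl while the molecule is still achiral. Ring B is then joined at C2 as its boronic acid, followed by hydrogenolysis, C3 hydroxylation and O-methylation.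
- Enabling feature: C3 of ring C carries oxygen trans to the C2 aryl group and alpha to the C4 carbonyl, which is hydrogen-bonded to the 5-hydroxyl of ring A. This is the site and face at which flavanone 3-hydroxylases oxidise 5-hydroxy-(2S)-flavanones.
- Stereochemistry: C2 is set by the chiral pyridine–oxazoline ligand in a palladium-catalysed conjugate addition (2S in the flavanone, named 2R once C3 bears oxygen). C3 is set by the enzyme, which takes only the 2S enantiomer and so should also raise the enantiomeric purity.

Key step: step 9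

Assumption: a recombinant plant flavanone 3-hydroxylase (the Petunia × hybrida enzyme or a homologue picked from a small panel) is taken to accept 14, which keeps the 5-hydroxy-4-keto (2S)-flavanone core of the natural substrates; the sense of induction of the ligand in step 7 is taken to follow that known for simple chromones and would be checked on the first batch.

**Route**

Step 1
Reactants: 1 2-methoxyhydroquinone (2-methoxybenzene-1,4-diol)
Product: 2 1,4-bis(benzyloxy)-2-methoxybenzene
Conditions: BnBr (2.3 equiv), K2CO3 (3 equiv), DMF, N2, rt to 50 °C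
Reagents that add atoms: benzyl bromide, BrCc1ccccc1
Why: Williamson ether synthesis on both phenols under carbonate base (under nitrogen, since the hydroquinone autoxidises in base), benzyl being chosen because it survives organolithium and palladium chemistry and leaves by neutral hydrogenolysis.

Step 2
Reactants: 2 1,4-bis(benzyloxy)-2-methoxybenzene
Product: 3 1,4-bis(benzyloxy)-2-bromo-5-methoxybenzene
Conditions: NBS (1.05 equiv), MeCN, 0 °C to rt, dark
Reagents that add atoms: N-bromosuccinimide, O=C1CCC(=O)N1Br
Why: Electrophilic aromatic bromination should go to the position para to the methoxy group and ortho to a benzyloxy group, the most activated and least hindered site, as in the bromination of 1,2,4-trimethoxybenzene.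

Step 3
Reactants: 3 1,4-bis(benzyloxy)-2-bromo-5-methoxybenzene
Product: 6 [2,5-bis(benzyloxy)-4-methoxyphenyl]boronic acid, via aryllithium 4 (not isolated), via lithium aryltriisopropoxyborate 5 (not isolated)
Conditions: n-BuLi (1.1 equiv), THF, −78 °C; B(OiPr)3 (1.5 equiv), −78 °C to rt; 1 M HCl to pH 5, 0 °C
Reagents that add atoms: triisopropyl borate, CC(C)OB(OC(C)C)OC(C)C; water, O
Why: Bromine–lithium exchange at −78 °C outruns deprotonation of the benzyl ethers, and trapping the aryllithium with the borate ester followed by mild acid hydrolysis is the standard lithiation–borylation route to an arylboronic acid.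

Step 4
Reactants: 7 1-(6-hydroxy-2,3,4-trimethoxyphenyl)ethanone
Product: 9 5,6,7-trimethoxy-4H-chromen-4-one, via enaminone 8 (not isolated)
Conditions: Me2NCH(OMe)2 (2 equiv), toluene, 100 °C; evaporate; conc. HCl, CH2Cl2, 40 °C
Reagents that add atoms: N,N-dimethylformamide dimethyl acetal, COC(OC)N(C)C
Why: Enaminone formation from the methyl ketone followed by acid-promoted conjugate addition of the only free phenol and loss of dimethylamine (addition–elimination) is the standard chromone synthesis, and it fixes O1 next to the unsubstituted C8.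

Step 5
Reactants: 9 5,6,7-trimethoxy-4H-chromen-4-one
Product: 11 5-hydroxy-6,7-dimethoxy-4H-chromen-4-one, via dichloroboryl ether 10 (not isolated)
Conditions: BCl3 (1.5 equiv), CH2Cl2, −78 to 0 °C; then ice water
Reagents that add atoms: none
Why: Chelation-directed Lewis acid ether cleavage, in which BCl3 bound to the C4 carbonyl oxygen cleaves only the peri 5-O-methyl group, is done on the achiral chromone so that no strong Lewis acid meets the later C2 stereocentre.

Step 6
Reactants: 11 5-hydroxy-6,7-dimethoxy-4H-chromen-4-one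
Product: 12 5-(benzyloxy)-6,7-dimethoxy-4H-chromen-4-one
Conditions: BnBr (1.5 equiv), K2CO3 (2 equiv), DMF, 60 °C
Reagents that add atoms: benzyl bromide, BrCc1ccccc1
Why: Williamson etherification of the hydrogen-bonded peri phenol needs warm DMF but is routine, and the benzyl ether keeps the 5-oxido-4-keto unit from binding the cationic palladium catalyst of the next step as an O,O-chelate and later leaves together with the ring B benzyl groups.

Step 7
Reactants: 12 5-(benzyloxy)-6,7-dimethoxy-4H-chromen-4-one; 6 [2,5-bis(benzyloxy)-4-methoxyphenyl]boronic acid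
Product: 13 (2S)-5-(benzyloxy)-2-[2,5-bis(benzyloxy)-4-methoxyphenyl]-6,7-dimethoxy-2,3-dihydro-4H-chromen-4-one
Conditions: 6 (2 equiv), Pd(OCOCF3)2 (5 mol%), (R)-4-tert-butyl-2-(pyridin-2-yl)-4,5-dihydrooxazole [(R)-t-BuPyOx, 6 mol%], NH4PF6 (30 mol%), H2O (5 equiv), ClCH2CH2Cl, 60 °C, air
Reagents that add atoms: none
Why: Palladium-catalysed asymmetric conjugate addition of an arylboronic acid to a chromone, in which the cationic aryl complex of divalent palladium with the pyridine–oxazoline ligand inserts the C2=C3 bond on the face left open by the tert-butyl group and water protonates the palladium enolate, so that the ligand sets C2, the (R) ligand being the hand expected to give 2S.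

Step 8
Reactants: 13 (2S)-5-(benzyloxy)-2-[2,5-bis(benzyloxy)-4-methoxyphenyl]-6,7-dimethoxy-2,3-dihydro-4H-chromen-4-one
Product: 14 (2S)-2-(2,5-dihydroxy-4-methoxyphenyl)-5-hydroxy-6,7-dimethoxy-2,3-dihydro-4H-chromen-4-one
Conditions: H2 (1 atm), 10% Pd/C, EtOAc/MeOH, rt; filtered and concentrated under argon
Reagents that add atoms: none
Why: Hydrogenolysis of the three aryl benzyl ethers over palladium on carbon is neutral, so neither the C2 stereocentre nor the ketone should be touched, and the air-sensitive hydroquinone is kept under argon and used at once.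

Step 9
Reactants: 14 (2S)-2-(2,5-dihydroxy-4-methoxyphenyl)-5-hydroxy-6,7-dimethoxy-2,3-dihydro-4H-chromen-4-one
Product: 15 (2R,3R)-2-(2,5-dihydroxy-4-methoxyphenyl)-3,5-dihydroxy-6,7-dimethoxy-2,3-dihydro-4H-chromen-4-one
Conditions: recombinant flavanone 3-hydroxylase (cell-free extract from E. coli), FeSO4 (0.1 mM), disodium 2-oxoglutarate (2 equiv), sodium ascorbate (5 mM), catalase, air, HEPES buffer pH 7.5, 5% DMSO, 30 °C
Reagents that add atoms: dioxygen, O=O
Why: The divalent iron of the enzyme binds 2-oxoglutarate and O2, and oxidative decarboxylation to succinate and CO2 leaves a tetravalent iron-oxo species that abstracts the C3 hydrogen trans to ring B and returns hydroxyl to the same face (radical rebound with retention), which forms the C3–O bond. The closest known reaction is the hydroxylation of (2S)-naringenin and (2S)-eriodictyol to their (2R,3R)-dihydroflavonols by this family of 2-oxoglutarate-dependent non-heme iron dioxygenases. No ring is closed. The new C3 stereocentre (R, hydroxyl trans to the C2 aryl group) is controlled by the active site, which presents only that hydrogen to the oxo group, and it is also the more stable diequatorial arrangement. The step needs site selectivity (C3–H rather than the benzylic C2–H, and no desaturation to the flavone), face selectivity and enantiomer selection, and all three rest on the chelated 5-hydroxy-4-keto unit of rings A and C and the equatorial ring B of the 2S enantiomer, through which 14 is held like the natural substrates; residual 2R material from step 7 should be left unchanged. Ascorbate keeps both the iron and the ring B hydroquinone reduced, and catalase removes hydrogen peroxide from uncoupled turnover.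

Step 10
Reactants: 15 (2R,3R)-2-(2,5-dihydroxy-4-methoxyphenyl)-3,5-dihydroxy-6,7-dimethoxy-2,3-dihydro-4H-chromen-4-one
Product: 16 (2R,3R)-2-{2,5-bis[(tert-butyldimethylsilyl)oxy]-4-methoxyphenyl}-3,5-dihydroxy-6,7-dimethoxy-2,3-dihydro-4H-chromen-4-one
Conditions: TBSCl (2.2 equiv), imidazole (4.5 equiv), DMF, 0 °C, argon
Reagents that add atoms: tert-butyldimethylsilyl chloride, CC(C)(C)[Si](C)(C)Cl
Why: Imidazole-mediated silylation should take the two free ring B phenols well before the hindered, carbonyl-bonded C3 secondary alcohol and the chelated 5-hydroxyl, as in the phenol-selective silylation of flavan-3-ols, and the near-neutral medium does not open ring C.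

Step 11
Reactants: 16 (2R,3R)-2-{2,5-bis[(tert-butyldimethylsilyl)oxy]-4-methoxyphenyl}-3,5-dihydroxy-6,7-dimethoxy-2,3-dihydro-4H-chromen-4-one
Product: 17 (2R,3R)-2-{2,5-bis[(tert-butyldimethylsilyl)oxy]-4-methoxyphenyl}-5-hydroxy-3,6,7-trimethoxy-2,3-dihydro-4H-chromen-4-one
Conditions: MeOTf (3 equiv), 2,6-di-tert-butyl-4-methylpyridine (4 equiv), CH2Cl2, 0 °C to rt
Reagents that add atoms: methyl trifluoromethanesulfonate, COS(=O)(=O)C(F)(F)F
Why: O-Alkylation of the C3 alcohol by methyl triflate with a hindered pyridine as acid scavenger uses a base too weak to form a phenoxide or an enolate, so the chelated 5-hydroxyl (a poor neutral nucleophile) should stay free and C2 and C3 keep their configuration.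

Step 12
Reactants: 17 (2R,3R)-2-{2,5-bis[(tert-butyldimethylsilyl)oxy]-4-methoxyphenyl}-5-hydroxy-3,6,7-trimethoxy-2,3-dihydro-4H-chromen-4-one
Product: 18 (2R,3R)-2-(2,5-dihydroxy-4-methoxyphenyl)-5-hydroxy-3,6,7-trimethoxy-2,3-dihydro-4H-chromen-4-one
Conditions: Bu4NF (2.4 equiv), AcOH (3 equiv), THF, 0 °C, argon
Reagents that add atoms: none
Why: Fluoride cleavage of the two aryl silyl ethers, buffered with acetic acid so that no free phenoxide can open ring C at C2 or let the hydroquinone autoxidise, should release the target with the 3-methoxy group and both stereocentres unchanged.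

**Compound list**

1 | 2-methoxyhydroquinone | COc1cc(O)ccc1O | starting material
2 | 1,4-bis(benzyloxy)-2-methoxybenzene | COc1cc(OCc2ccccc2)ccc1OCc1ccccc1 | intermediate
3 | 1,4-bis(benzyloxy)-2-bromo-5-methoxybenzene | COc1cc(OCc2ccccc2)c(Br)cc1OCc1ccccc1 | intermediate
4 | [2,5-bis(benzyloxy)-4-methoxyphenyl]lithium | COc1cc(OCc2ccccc2)c([Li])cc1OCc1ccccc1 | intermediate (not isolated)
5 | lithium [2,5-bis(benzyloxy)-4-methoxyphenyl]tri(propan-2-yloxy)borate | [Li+].COc1cc(OCc2ccccc2)c([B-](OC(C)C)(OC(C)C)OC(C)C)cc1OCc1ccccc1 | intermediate (not isolated)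
6 | [2,5-bis(benzyloxy)-4-methoxyphenyl]boronic acid | COc1cc(OCc2ccccc2)c(B(O)O)cc1OCc1ccccc1 | intermediate
7 | 1-(6-hydroxy-2,3,4-trimethoxyphenyl)ethanone | CC(=O)c1c(O)cc(OC)c(OC)c1OC | starting material
8 | (E)-3-(dimethylamino)-1-(6-hydroxy-2,3,4-trimethoxyphenyl)prop-2-en-1-one | CN(C)/C=C/C(=O)c1c(O)cc(OC)c(OC)c1OC | intermediate (not isolated)
9 | 5,6,7-trimethoxy-4H-chromen-4-one | COc1cc2occc(=O)c2c(OC)c1OC | intermediate
10 | 5-(dichloroboryloxy)-6,7-dimethoxy-4H-chromen-4-one | COc1cc2occc(=O)c2c(OB(Cl)Cl)c1OC | intermediate (not isolated)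
11 | 5-hydroxy-6,7-dimethoxy-4H-chromen-4-one | COc1cc2occc(=O)c2c(O)c1OC | intermediate
12 | 5-(benzyloxy)-6,7-dimethoxy-4H-chromen-4-one | COc1cc2occc(=O)c2c(OCc3ccccc3)c1OC | intermediate
13 | (2S)-5-(benzyloxy)-2-[2,5-bis(benzyloxy)-4-methoxyphenyl]-6,7-dimethoxy-2,3-dihydro-4H-chromen-4-one | COc1cc(OCc2ccccc2)c([C@H]2Oc3cc(OC)c(OC)c(OCc4ccccc4)c3C(=O)C2)cc1OCc1ccccc1 | intermediate
14 | (2S)-2-(2,5-dihydroxy-4-methoxyphenyl)-5-hydroxy-6,7-dimethoxy-2,3-dihydro-4H-chromen-4-one | COc1cc(O)c([C@H]2Oc3cc(OC)c(OC)c(O)c3C(=O)C2)cc1O | intermediate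
15 | (2R,3R)-2-(2,5-dihydroxy-4-methoxyphenyl)-3,5-dihydroxy-6,7-dimethoxy-2,3-dihydro-4H-chromen-4-one | COc1cc(O)c([C@H]2Oc3cc(OC)c(OC)c(O)c3C(=O)[C@@H]2O)cc1O | intermediate
16 | (2R,3R)-2-{2,5-bis[(tert-butyldimethylsilyl)oxy]-4-methoxyphenyl}-3,5-dihydroxy-6,7-dimethoxy-2,3-dihydro-4H-chromen-4-one | COc1cc(O[Si](C)(C)C(C)(C)C)c([C@H]2Oc3cc(OC)c(OC)c(O)c3C(=O)[C@@H]2O)cc1O[Si](C)(C)C(C)(C)C | intermediate
17 | (2R,3R)-2-{2,5-bis[(tert-butyldimethylsilyl)oxy]-4-methoxyphenyl}-5-hydroxy-3,6,7-trimethoxy-2,3-dihydro-4H-chromen-4-one | COc1cc(O[Si](C)(C)C(C)(C)C)c([C@H]2Oc3cc(OC)c(OC)c(O)c3C(=O)[C@@H]2OC)cc1O[Si](C)(C)C(C)(C)C | intermediate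
18 | (2R,3R)-2-(2,5-dihydroxy-4-methoxyphenyl)-5-hydroxy-3,6,7-trimethoxy-2,3-dihydro-4H-chromen-4-one | COc1cc(O)c([C@H]2Oc3cc(OC)c(OC)c(O)c3C(=O)[C@@H]2OC)cc1O | target

**Step count**

Total: 12 steps. Longest linear sequence: 9 steps (steps 1, 2, 3, 7, 8, 9, 10, 11, 12 from 1; the ring A branch, steps 4, 5, 6 and then 7 to 12 from 7, is equally long).

**Steps most likely to fail**

Step 9. The enzyme may bind the unusual 2',5'-dihydroxy-4'-methoxy ring B or the 6,7-dimethoxy ring A poorly, giving low turnover, and the hydroquinone may autoxidise in the aerated buffer. The fallback is a chemical hydroxylation that sets out from 13. Soft enolisation (Me3SiOTf, Et3N, CH2Cl2, 0 °C) should give the trimethylsilyl enol ether F1 without passing through a free enolate that could open ring C. Rubottom oxidation with dimethyldioxirane (acetone, −20 °C) should epoxidise the enol ether on the face away from ring B to the siloxy epoxide F2. On work-up with citric acid in methanol this should collapse to the trans hydroxy ketone F3. Hydrogenolysis of the three benzyl ethers (H2, Pd/C, EtOAc/MeOH) comes back to the route at 15.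

Step 7. Protodeboronation of the electron-rich ortho-alkoxy boronic acid may outrun transmetallation, insertion into the electron-rich chromone may be slow, and the ortho substituent may erode facial selectivity. The fallback builds the flavanone by condensation and sets out from 2 and 7. Vilsmeier–Haack formylation of 2 (POCl3, DMF, 0 °C to 60 °C) should give 2,5-bis(benzyloxy)-4-methoxybenzaldehyde F4. Claisen–Schmidt condensation with 7 (KOH, EtOH, rt) should give the chalcone F5. Oxa-Michael ring closure (NaOAc, EtOH, reflux) should give the racemic flavanone F6. BCl3 with pentamethylbenzene (CH2Cl2, −78 to 0 °C) should remove both benzyl groups and the chelated 5-O-methyl to give the racemic triphenol F7; no stereochemical information is at risk here because the material is racemic. F7 is then submitted to the hydroxylase under the conditions of step 9, which should convert only its 2S half in a kinetic resolution, so the fallback comes back to the route at 15. The unreacted 2R flavanone could be racemised through its chalcone with mild base and recycled.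

Step 11. Alkylation of the hindered, hydrogen-bonded C3 alcohol may be slow, allowing competing methylation of the 5-hydroxyl or loss of a silyl group to adventitious triflic acid. The fallback changes both the protecting group and the alkylation regime and sets out from 15. Benzylation with BnBr and K2CO3 in acetone at rt, which alkylates only the two ring B phenols, should give the dibenzyl ether F8. Purdie methylation (MeI, Ag2O, CH2Cl2, dark, rt) should give the methyl ether F9. Hydrogenolysis (H2, Pd/C, EtOAc) comes back to the route at 18.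

**Further compounds**

F1 | step 9 | (2S)-5-(benzyloxy)-2-[2,5-bis(benzyloxy)-4-methoxyphenyl]-6,7-dimethoxy-4-(trimethylsilyloxy)-2H-chromene | COc1cc(OCc2ccccc2)c([C@H]2Oc3cc(OC)c(OC)c(OCc4ccccc4)c3C(O[Si](C)(C)C)=C2)cc1OCc1ccccc1
F2 | step 9 | (2R)-5-(benzyloxy)-2-[2,5-bis(benzyloxy)-4-methoxyphenyl]-3,4-epoxy-6,7-dimethoxy-4-(trimethylsilyloxy)chromane, oxirane oxygen trans to ring B | COc1cc(OCc2ccccc2)c([C@H]2Oc3cc(OC)c(OC)c(OCc4ccccc4)c3[C@]4(O[Si](C)(C)C)O[C@H]24)cc1OCc1ccccc1
F3 | step 9 | (2R,3R)-5-(benzyloxy)-2-[2,5-bis(benzyloxy)-4-methoxyphenyl]-3-hydroxy-6,7-dimethoxy-2,3-dihydro-4H-chromen-4-one | COc1cc(OCc2ccccc2)c([C@H]2Oc3cc(OC)c(OC)c(OCc4ccccc4)c3C(=O)[C@@H]2O)cc1OCc1ccccc1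
F4 | step 7 | 2,5-bis(benzyloxy)-4-methoxybenzaldehyde | COc1cc(OCc2ccccc2)c(C=O)cc1OCc1ccccc1
F5 | step 7 | (E)-3-[2,5-bis(benzyloxy)-4-methoxyphenyl]-1-(6-hydroxy-2,3,4-trimethoxyphenyl)prop-2-en-1-one | COc1cc(OCc2ccccc2)c(/C=C/C(=O)c2c(O)cc(OC)c(OC)c2OC)cc1OCc1ccccc1
F6 | step 7 | racemic 2-[2,5-bis(benzyloxy)-4-methoxyphenyl]-5,6,7-trimethoxy-2,3-dihydro-4H-chromen-4-one | COc1cc(OCc2ccccc2)c(C2CC(=O)c3c(OC)c(OC)c(OC)cc3O2)cc1OCc1ccccc1
F7 | step 7 | racemic 2-(2,5-dihydroxy-4-methoxyphenyl)-5-hydroxy-6,7-dimethoxy-2,3-dihydro-4H-chromen-4-one | COc1cc(O)c(C2CC(=O)c3c(O)c(OC)c(OC)cc3O2)cc1O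
F8 | step 11 | (2R,3R)-2-[2,5-bis(benzyloxy)-4-methoxyphenyl]-3,5-dihydroxy-6,7-dimethoxy-2,3-dihydro-4H-chromen-4-one | COc1cc(OCc2ccccc2)c([C@H]2Oc3cc(OC)c(OC)c(O)c3C(=O)[C@@H]2O)cc1OCc1ccccc1
F9 | step 11 | (2R,3R)-2-[2,5-bis(benzyloxy)-4-methoxyphenyl]-5-hydroxy-3,6,7-trimethoxy-2,3-dihydro-4H-chromen-4-one | COc1cc(OCc2ccccc2)c([C@H]2Oc3cc(OC)c(OC)c(O)c3C(=O)[C@@H]2OC)cc1OCc1ccccc1
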